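**Plan**

1. Ring numbering used here: C1 is the carbonyl carbon between C2 (OMe) and C6 (side chain), C4 is the other carbonyl, C3 and C5 are the ring CH carbons. The enabling feature is that C2–C1–C6 is the α-carbon/carbonyl/α′-carbon array of an open-chain ketone, while C3–C4–C5 is a symmetric three-carbon unit that maps onto a 2-substituted malonaldehyde.
2. Retrosynthesis: quinone ⇒ 4-aminophenol ⇒ 4-nitrophenol (nitrogen on C4 as latent quinone oxygen). Ring bonds C2–C3 and C5–C6 are then cut together ([3+3]) to sodium nitromalonaldehyde and the open-chain ketone (5R)-5-hydroxy-1-methoxyhexadecan-2-one.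
3. The ketone is cut at its C3–C4 bond to methyl 4-methoxyacetoacetate and (R)-1,2-epoxytridecane (acyl lactone, then decarboxylation). The epoxide is cut to (R)-epichlorohydrin and decylmagnesium bromide.
4. Forward: the chain is joined first (C10 + C3, then the acetoacetate unit). The only ring is then closed by a double aldol condensation with aromatisation. The side-chain acetate is installed, the nitro group is reduced, and the quinone is unveiled in the last step.
5. Stereochemistry: the single (R) centre is the stereocentre of (R)-epichlorohydrin; its C–O bond is never broken and it is never α to a carbonyl group.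

Key step: step 5

Remark: the stereocentre of the target is read from the SMILES as (R) (OAc > CH2–ring > undecyl > H); sodium nitromalonaldehyde is used as its commercial monohydrate, a shock-sensitive solid that is handled moist and behind a shield.

**Route**

Step 1
Reactants: 1 (R)-epichlorohydrin; 2 decylmagnesium bromide
Product: 3 (2R)-1-chlorotridecan-2-ol
Conditions: CuI (10 mol %), THF/Et2O, −40 to −20 °C; then 1 M HCl, 0 °C
Reagents that add atoms: none
Why: Copper-catalysed Grignard opening of the epoxide at its unsubstituted CH2 (SN2) should be much faster than displacement of chloride, and the stereocentre of 1 keeps its C–O bond, so (R) is carried over unchanged.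

Step 2
Reactants: 3 (2R)-1-chlorotridecan-2-ol
Product: 4 (R)-1,2-epoxytridecane
Conditions: NaOH (powdered), Et2O, rt
Reagents that add atoms: none
Why: Intramolecular Williamson etherification (3-exo-tet) of the chlorohydrin alkoxide closes the new epoxide on the former CH2Cl carbon without touching the stereocentre, so the (R)-epoxide should result.

Step 3
Reactants: 4 (R)-1,2-epoxytridecane; 5 methyl 4-methoxy-3-oxobutanoate
Product: 6 (5R)-3-(methoxyacetyl)-5-undecyloxolan-2-one
Conditions: NaOMe, MeOH, 65 °C; then cold 1 M HCl
Reagents that add atoms: none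
Why: In this classical β-keto ester/epoxide alkylation–lactonisation the sodium enolate of 5 opens the epoxide at the terminal CH2 (SN2, stereocentre untouched) and the alkoxide formed closes on the ester (5-exo-trig, loss of methoxide) to the α-acyl-γ-butyrolactone, which is protected as its stabilised enolate until the quench; C3 of 6 is a labile centre of no consequence.

Step 4
Reactants: 6 (5R)-3-(methoxyacetyl)-5-undecyloxolan-2-one
Product: 8 (5R)-5-hydroxy-1-methoxyhexadecan-2-one, via keto acid 7 (not isolated)
Conditions: 1 M H2SO4 (aq.)/1,4-dioxane, 90 °C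
Reagents that add atoms: none
Why: Ketonic hydrolysis of an α-acyl lactone: acid-catalysed acyl–oxygen hydrolysis gives β-keto acid 7, which loses CO2 through the usual cyclic transition state and so drives the lactone/hydroxy acid equilibrium forward; the carbinol C–O bond is never cleaved, so (R) is kept, and 8 may sit partly as its cyclic hemiketal and is used as such.

Step 5
Reactants: 8 (5R)-5-hydroxy-1-methoxyhexadecan-2-one; 9 sodium nitromalonaldehyde
Product: 12 2-[(2R)-2-hydroxytridecyl]-6-methoxy-4-nitrophenol, via open-chain nitronate 10 (not isolated), via sodium phenolate 11 (not isolated)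
Conditions: NaOH, EtOH/H2O, rt, dark, several days; then 1 M HCl, 0 °C
Reagents that add atoms: none
Why: Hydroxide enolises 8 towards C3 and C1 (in either order; 10 is drawn for first attack at C3): the first enolate adds to one formyl carbon of the nitromalonaldehyde anion and loses water to give open-chain nitronate 10, the second α-carbon then adds to the remaining formyl group, and a second dehydration gives a 4-nitrocyclohexa-2,5-dienone that tautomerises to phenolate 11, so both ring bonds C2–C3 and C5–C6 arise in one pot. The closest known reaction type is the classical [3+3] condensation of sodium nitromalonaldehyde with ketones that carry two α-methylene groups, which gives 2,6-disubstituted 4-nitrophenols. The only ring is closed by a 6-(enolendo)-exo-trig aldol addition, and the dehydration/aromatisation that follows should make the sequence irreversible. No new stereocentre is formed; the (R)-carbinol is γ to the ketone, cannot be enolised, and its C–O bond is not touched. The step needs cross- over self-condensation and a single constitution: nitromalonaldehyde has no enolisable hydrogen and is far more electrophilic than the ketone carbonyl, and because the three-carbon partner is symmetric and a benzene ring can form only when both α-carbons of the same carbonyl are used, the unsymmetrical ketone can give only the 2-alkyl-6-methoxy-4-nitrophenol. The nitro group, which makes the dialdehyde a stable and reactive salt, ends up on C4 as the precursor of the second quinone oxygen.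

Step 6
Reactants: 12 2-[(2R)-2-hydroxytridecyl]-6-methoxy-4-nitrophenol
Product: 14 (2R)-1-(2-hydroxy-3-methoxy-5-nitrophenyl)tridecan-2-yl acetate, via diacetate 13 (not isolated)
Conditions: Ac2O (2.5 equiv), pyridine, DMAP (cat.), CH2Cl2, rt; then pyrrolidine (1.6 equiv), 0 °C
Reagents that add atoms: acetic anhydride, CC(=O)OC(C)=O
Why: Exhaustive DMAP-catalysed acetylation is followed by chemoselective aminolysis of the activated nitrophenyl ester by pyrrolidine, which should leave the unactivated secondary alkyl acetate untouched; the configuration is retained because only O–H and O–acyl bonds change.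

Step 7
Reactants: 14 (2R)-1-(2-hydroxy-3-methoxy-5-nitrophenyl)tridecan-2-yl acetate
Product: 15 (2R)-1-(5-amino-2-hydroxy-3-methoxyphenyl)tridecan-2-yl acetate
Conditions: H2 (1 atm), Pd/C, EtOAc, rt; used at once under argon
Reagents that add atoms: none
Why: Catalytic hydrogenation of an aromatic nitro group to the aniline is routine, and the homobenzylic acetate and the aryl methyl ether are inert under these conditions.

Step 8
Reactants: 15 (2R)-1-(5-amino-2-hydroxy-3-methoxyphenyl)tridecan-2-yl acetate
Product: 17 (2R)-1-(5-methoxy-3,6-dioxocyclohexa-1,4-dien-1-yl)tridecan-2-yl acetate (CNP0137521.1), via quinone imine 16 (not isolated)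
Conditions: FeCl3 (2.5 equiv), 0.5 M HCl (aq.)/MeCN, 0 °C to rt
Reagents that add atoms: water, O
Why: Classical aminophenol-to-quinone oxidation: two-electron oxidation of the 4-aminophenol by FeCl3 gives quinone monoimine 16, which is hydrolysed at once in the acidic aqueous medium to the quinone and ammonium ion, while the acid keeps unreacted amine protonated and so should suppress amine–quinone coupling.

**Compound list**

1 | (R)-epichlorohydrin, (2R)-2-(chloromethyl)oxirane | ClC[C@H]1CO1 | starting material
2 | decylmagnesium bromide | CCCCCCCCCC[Mg]Br | starting material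
3 | (2R)-1-chlorotridecan-2-ol | CCCCCCCCCCC[C@H](CCl)O | intermediate
4 | (R)-1,2-epoxytridecane, (2R)-2-undecyloxirane | CCCCCCCCCCC[C@@H]1CO1 | intermediate
5 | methyl 4-methoxy-3-oxobutanoate (methyl 4-methoxyacetoacetate) | COCC(=O)CC(=O)OC | starting material
6 | (5R)-3-(methoxyacetyl)-5-undecyloxolan-2-one, C3 epimers and enol | CCCCCCCCCCC[C@@H]1CC(C(=O)COC)C(=O)O1 | intermediate
7 | (4R)-4-hydroxy-2-(methoxyacetyl)pentadecanoic acid, keto acid, not isolated | CCCCCCCCCCC[C@H](CC(C(=O)O)C(=O)COC)O | intermediate
8 | (5R)-5-hydroxy-1-methoxyhexadecan-2-one | CCCCCCCCCCC[C@H](CCC(=O)COC)O | intermediate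
9 | sodium nitromalonaldehyde, sodium 2-nitro-3-oxoprop-1-en-1-olate, used as monohydrate | [Na+].[O-]C=C(C=O)[N+](=O)[O-] | starting material
10 | sodium nitronate of 4-[(2R)-2-hydroxytridecyl]-6-methoxy-2-nitro-5-oxohex-3-enal, open-chain mono-condensation product, not isolated | CCCCCCCCCCC[C@H](CC(=CC(C=O)=[N+]([O-])[O-])C(=O)COC)O.[Na+] | intermediate
11 | sodium 2-[(2R)-2-hydroxytridecyl]-6-methoxy-4-nitrophenolate, not isolated | CCCCCCCCCCC[C@H](Cc1cc(cc(OC)c1[O-])[N+](=O)[O-])O.[Na+] | intermediate
12 | 2-[(2R)-2-hydroxytridecyl]-6-methoxy-4-nitrophenol | CCCCCCCCCCC[C@H](Cc1cc(cc(OC)c1O)[N+](=O)[O-])O | intermediate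
13 | (2R)-1-(2-acetoxy-3-methoxy-5-nitrophenyl)tridecan-2-yl acetate, diacetate, not isolated | CCCCCCCCCCC[C@H](Cc1cc(cc(OC)c1OC(C)=O)[N+](=O)[O-])OC(C)=O | intermediate
14 | (2R)-1-(2-hydroxy-3-methoxy-5-nitrophenyl)tridecan-2-yl acetate | CCCCCCCCCCC[C@H](Cc1cc(cc(OC)c1O)[N+](=O)[O-])OC(C)=O | intermediate
15 | (2R)-1-(5-amino-2-hydroxy-3-methoxyphenyl)tridecan-2-yl acetate | CCCCCCCCCCC[C@H](Cc1cc(N)cc(OC)c1O)OC(C)=O | intermediate
16 | (2R)-1-(3-imino-5-methoxy-6-oxocyclohexa-1,4-dien-1-yl)tridecan-2-yl acetate, quinone monoimine, not isolated | CCCCCCCCCCC[C@H](CC1=CC(=N)C=C(OC)C1=O)OC(C)=O | intermediate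
17 | (2R)-1-(5-methoxy-3,6-dioxocyclohexa-1,4-dien-1-yl)tridecan-2-yl acetate, 2-[(2R)-2-acetoxytridecyl]-6-methoxy-1,4-benzoquinone | CCCCCCCCCCC[C@H](CC1=CC(=O)C=C(OC)C1=O)OC(C)=O | target

**Count and risks**

Total step count: 8. Longest linear sequence: 8 steps (1 to 17).

The three steps most likely to fail:

Step 5, the [3+3] annulation. The double condensation may stall after the first aldol step or run slowly because the γ-hydroxy ketone is partly tied up as its cyclic hemiketal, and self-condensation of the ketone or decay of the nitromalonaldehyde salt may compete over the long reaction time. The fallback gives up ring construction and attaches the chain to a ready-made guaiacol ring; it sets out from epoxide 4 and comes back at 12. Guaiacol is protected (MOMCl, i-Pr2NEt, CH2Cl2) as 1-methoxy-2-(methoxymethoxy)benzene F1. Directed ortho-lithiation next to the MOM ether (n-BuLi, THF, 0 °C) should give [3-methoxy-2-(methoxymethoxy)phenyl]lithium F2. F2 should open 4 at its terminal carbon (BF3·OEt2, THF, −78 °C) to give (2R)-1-[3-methoxy-2-(methoxymethoxy)phenyl]tridecan-2-ol F3. Acidic methanolysis (HCl, MeOH, 40 °C) removes the MOM group to give 2-[(2R)-2-hydroxytridecyl]-6-methoxyphenol F4. Nitration para to the phenol, whose two ortho positions are blocked (HNO3, AcOH, 10 °C), should then give 12.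

Step 3, the enolate/epoxide alkylation–lactonisation. Opening of the unactivated epoxide by the stabilised enolate may be sluggish, so that methanolysis of the epoxide and retro-Claisen deacylation of the acyl lactone take over. The fallback replaces steps 3 and 4; it sets out from 4 and comes back at 8. Dilithium acetate (AcOH, 2 equiv LDA, THF, 0 to 45 °C) should open 4 at the terminal carbon to give (4R)-4-hydroxypentadecanoic acid F5. F5 lactonises on acidic work-up (TsOH cat., toluene, 80 °C) to (5R)-5-undecyloxolan-2-one F6. Single addition of methoxymethyllithium (from tributyl(methoxymethyl)stannane and n-BuLi, THF, −78 °C) to the lactone carbonyl should give the lithium lactolate and, on work-up, 8.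

Step 8, the aminophenol oxidation. Unoxidised aminophenol may couple with the quinone imine or the quinone (indoaniline and aminoquinone formation), or over-oxidation may set in before hydrolysis is complete. The fallback removes the nitrogen before the oxidation; it sets out from 15 and comes back at 17. Diazotisation (NaNO2, aq. H2SO4/THF, 0 °C) should give 3-[(2R)-2-acetoxytridecyl]-4-hydroxy-5-methoxybenzenediazonium hydrogen sulfate F7. Reduction with H3PO2 (0 °C to rt) should give (2R)-1-(2-hydroxy-3-methoxyphenyl)tridecan-2-yl acetate F8. Teuber oxidation of this phenol, whose ortho positions are both blocked, with potassium nitrosodisulfonate (KSO3)2NO (KH2PO4, H2O/acetone, rt) should give the para-quinone 17.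

**Further compounds**

F1 | step 5 | 1-methoxy-2-(methoxymethoxy)benzene | COCOc1ccccc1OC
F2 | step 5 | [3-methoxy-2-(methoxymethoxy)phenyl]lithium | [Li]c1cccc(OC)c1OCOC
F3 | step 5 | (2R)-1-[3-methoxy-2-(methoxymethoxy)phenyl]tridecan-2-ol | CCCCCCCCCCC[C@H](Cc1cccc(OC)c1OCOC)O
F4 | step 5 | 2-[(2R)-2-hydroxytridecyl]-6-methoxyphenol | CCCCCCCCCCC[C@H](Cc1cccc(OC)c1O)O
F5 | step 3 | (4R)-4-hydroxypentadecanoic acid | CCCCCCCCCCC[C@H](CCC(=O)O)O
F6 | step 3 | (5R)-5-undecyloxolan-2-one | CCCCCCCCCCC[C@@H]1CCC(=O)O1
F7 | step 8 | 3-[(2R)-2-acetoxytridecyl]-4-hydroxy-5-methoxybenzenediazonium hydrogen sulfate | CCCCCCCCCCC[C@H](Cc1cc(cc(OC)c1O)[N+]#N)OC(C)=O.OS(=O)(=O)[O-]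
F8 | step 8 | (2R)-1-(2-hydroxy-3-methoxyphenyl)tridecan-2-yl acetate | CCCCCCCCCCC[C@H](Cc1cccc(OC)c1O)OC(C)=O
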